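**Plan**

1. Daucane numbering: C1 is the quaternary fusion carbon with methyl C15; C2 and C3 are CH2; C4 is the isopropyl carbinol; C5 is the fusion CH; C6 carries the ester; C7 is CH2; C8 is the spiro-epoxide carbon with C14; C9 and C10 carry the diol. β is the face of C15, α the opposite face.
2. The retrosynthesis cuts the C6–O acyl bond, the epoxide oxygen, C8=C14, the C4–isopropyl bond and the C9/C10 C–O bonds, then C1–C5 and C1–C10. Ring carbons C5–C10, with oxygen on C6 and C8, are a 2,4-dimethoxyphenyl ring (ipso carbon C5), and C1 with C15 is a methyl-bearing carbene carbon tied to C5 by the chain C2(=O)–C3–C4.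
3. Forward, the arylpropanoic acid becomes the α-methyl diazoketone. One copper-catalysed arene cyclopropanation and norcaradiene opening then closes the five-membered ring and widens the benzene ring to the seven-membered ring.
4. The two enol ethers are then told apart (C6 ketal, C8 enone), C9=C10 is dihydroxylated, C8 is methylenated, the C2 carbonyl is moved to C4 (Wharton), isopropyl is added, C6 is reduced and acylated, and the epoxide is made last.
5. Stereochemistry: C1 comes from the chiral copper–bis(oxazoline) catalyst; C5, C9/C10 and C4 from attack on the face opposite C15; C6 from hydride delivery by the C4 hydroxyl; C8 from epoxidation directed by the C9 hydroxyl.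

Key step: step 3

Assumption: the sense of induction of the copper–bis(oxazoline) catalyst follows the ligand antipode, so the antipode that leads to (8aR)-7 is used; the other antipode would give the mirror-image series.

**Step 1**
Reactants: 1 3-(2,4-dimethoxyphenyl)propanoic acid
Product: 2 3-(2,4-dimethoxyphenyl)propanoyl chloride
Conditions: (COCl)2 (1.3 equiv), DMF (cat.), CH2Cl2, 0 °C to rt; evaporate, use crude
Reagents that add atoms: oxalyl chloride, O=C(Cl)C(Cl)=O
Why: Acid chloride formation through the chloroiminium (Vilsmeier-type) catalyst is routine, and without a Lewis acid the ring is not acylated, the free ortho carbon being meta to both methoxy groups.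

**Step 2**
Reactants: 2 3-(2,4-dimethoxyphenyl)propanoyl chloride; 3 N-ethyl-N-nitrosourea
Product: 5 2-diazo-5-(2,4-dimethoxyphenyl)pentan-3-one, via diazoethane 4 (not isolated)
Conditions: 3, KOH (aq), Et2O, −10 °C, ethereal layer dried over KOH pellets (about 3 equiv of 4); then 2 in Et2O, −20 °C to 0 °C
Reagents that add atoms: none
Why: Acylation of a diazoalkane by an acid chloride (the diazoketone synthesis of the Arndt–Eistert sequence) should give the α-methyl diazoketone, the excess diazoethane taking up HCl as chloroethane so that no α-chloroketone forms.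

**Step 3**
Reactants: 5 2-diazo-5-(2,4-dimethoxyphenyl)pentan-3-one
Product: 7 azulenone (8aR)-4,6-dimethoxy-8a-methyl-3,8a-dihydroazulen-1(2H)-one, via norcaradiene 6 (not isolated)
Conditions: Cu(MeCN)4PF6 (monovalent copper, 5 mol%), 2,2'-isopropylidenebis[(4R)-4-phenyl-2-oxazoline] or its (4S) antipode (6 mol%), NaB[3,5-(CF3)2C6H3]4 (6 mol%), CH2Cl2, reflux, slow addition of 5; filter through basic alumina
Reagents that add atoms: none
Why: Loss of N2 gives an electrophilic copper carbenoid that adds across the ipso–ortho bond C5–C10 of the arene to form norcaradiene 6, whose disrotatory 6π electrocyclic opening of the C5–C10 bond gives cycloheptatriene 7; this is the intramolecular Büchner reaction, known for aryl diazoketones and their α-methyl homologues under copper–bis(oxazoline) catalysis. The five-membered ring closes in the [2+1] addition itself, C1 being tied to C5 through the three-atom tether C2–C4 (a bicyclo[3.1.0] unit), and the seven-membered ring arises from the six-membered arene when C1 ends up inserted between C5 and C10. C1 is the only stereocentre that survives and is set by the C2-symmetric ligand, which decides the face of the arene plane that meets the methyl-bearing carbenoid carbon; the cyclopropane centres C5 and C10 vanish on opening. The step needs regioselectivity between the two ipso–ortho bonds, which the ortho methoxy group secures by blocking C5–C6, and chemoselectivity over formal aromatic C–H insertion, which is helped because the free ortho carbon is meta to both donors while the ipso carbon is activated by both.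

**Step 4**
Reactants: 7 azulenone (8aR)-4,6-dimethoxy-8a-methyl-3,8a-dihydroazulen-1(2H)-one
Product: 9 enone ketal 6,6-ethylenedioxy-1β-methyl-5αH-bicyclo[5.3.0]dec-9-ene-2,8-dione, via bis-dioxolane 8 (not isolated)
Conditions: HOCH2CH2OH (10 equiv), PPTS (10 mol%), CH2Cl2, 0 °C to rt; then acetone/H2O (10:1), PPTS, rt
Reagents that add atoms: ethylene glycol, OCCO; water, O
Why: Acid-catalysed trans-ketalisation (C-protonation of each enol ether, capture of the oxocarbenium ion by the diol) followed by selective hydrolysis of the allylic ketal, which ionises to a conjugated oxocarbenium ion and ends as a conjugated enone while the C6 ketal is then deactivated by the β-carbonyl, should give 9; the proton reaches C5 from the α face, opposite the C15 methyl on the adjoining quaternary carbon, as electrophiles do in steroidal 5-enes, which sets the trans ring fusion.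

**Step 5**
Reactants: 9 enone ketal
Product: 10 diol 6,6-ethylenedioxy-9α,10α-dihydroxy-1β-methyl-5αH-bicyclo[5.3.0]decane-2,8-dione
Conditions: OsO4 (5 mol%), NMO (1.5 equiv), acetone/H2O (4:1), rt
Reagents that add atoms: osmium tetroxide (catalytic oxygen carrier), O=[Os](=O)(=O)=O; N-methylmorpholine N-oxide, C[N+]1([O-])CCOCC1; water, O
Why: Upjohn dihydroxylation (suprafacial [3+2] osmylation, NMO as terminal oxidant) of the only C=C bond, an enone that reacts slowly but cleanly, should take place from the α face because the C15 methyl on the neighbouring quaternary C1 shields the β face of C10, giving the cis-9α,10α-diol.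

**Step 6**
Reactants: 10 diol
Product: 11 acetonide 6,6-ethylenedioxy-9α,10α-isopropylidenedioxy-1β-methyl-5αH-bicyclo[5.3.0]decane-2,8-dione
Conditions: CH2=C(OMe)CH3 (2 equiv), PPTS (5 mol%), CH2Cl2, 0 °C
Reagents that add atoms: 2-methoxypropene, COC(C)=C
Why: Acid-catalysed acetal formation with the enol ether closes the five-membered acetonide on the cis-diol faster than the C6 dioxolane can exchange, and it masks the α-ketol and the C10 aldol-type hydroxyl before the basic steps.

**Step 7**
Reactants: 11 acetonide; 12 methyltriphenylphosphonium bromide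
Product: 14 methylene ketone 6,6-ethylenedioxy-9α,10α-isopropylidenedioxy-1β-methyl-8-methylene-5αH-bicyclo[5.3.0]decan-2-one, via methylenetriphenylphosphorane 13 (not isolated)
Conditions: 12 (1.3 equiv), KOtBu (1.2 equiv), THF, 0 °C; then 11, −78 °C to 0 °C
Reagents that add atoms: none
Why: Wittig methylenation should take the C8 ketone, which is activated by its α-oxygen and flanked by a CH2 group, in preference to the C2 cyclopentanone that sits next to the quaternary C1 and is as sluggish toward ylides as a steroidal 17-ketone.

**Step 8**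
Reactants: 14 methylene ketone
Product: 16 cyclopentenone 6,6-ethylenedioxy-9α,10α-isopropylidenedioxy-1β-methyl-8-methylene-5αH-bicyclo[5.3.0]dec-3-en-2-one, via trimethylsilyl enol ether 15 (not isolated)
Conditions: LiN(iPr)2 (1.2 equiv), THF, −78 °C; Me3SiCl (1.5 equiv); then Pd(OAc)2 (1.1 equiv), MeCN, rt
Reagents that add atoms: none
Why: Saegusa–Ito oxidation: the ketone can enolise only toward C3 because C1 is quaternary, and divalent palladium turns the silyl enol ether into the enone through an oxa-π-allyl complex and β-hydride elimination of a C4 hydrogen.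

**Step 9**
Reactants: 16 cyclopentenone
Product: 17 epoxy ketone 3α,4α-epoxy-6,6-ethylenedioxy-9α,10α-isopropylidenedioxy-1β-methyl-8-methylene-5αH-bicyclo[5.3.0]decan-2-one
Conditions: H2O2 (30% aq, 3 equiv), NaOH (aq, 0.5 equiv), MeOH, 0 °C
Reagents that add atoms: hydrogen peroxide, OO
Why: Weitz–Scheffer nucleophilic epoxidation (conjugate addition of hydroperoxide, then ring closure of the enolate on oxygen) touches only the electron-poor enone, not the 1,1-disubstituted alkene, and should come from the α face of C4, away from C6 and C15, although the two new centres are erased in steps 10 and 11.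

**Step 10**
Reactants: 17 epoxy ketone
Product: 19 allylic alcohol 6,6-ethylenedioxy-9α,10α-isopropylidenedioxy-1β-methyl-8-methylene-5αH-bicyclo[5.3.0]dec-2-en-4α-ol, via epoxy hydrazone 18 (not isolated)
Conditions: N2H4·H2O (3 equiv), AcOH (0.2 equiv), MeOH, 0 °C to rt, under argon
Reagents that add atoms: none
Why: Wharton transposition: the epoxy hydrazone opens to an alkenyl diazene that loses N2, which leaves the C4–O bond in place as the 4α-alcohol and the double bond at C2=C3, while ketal, acetonide and the isolated alkene do not react with hydrazine when air (diimide) is kept out.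

**Step 11**
Reactants: 19 allylic alcohol
Product: 20 transposed enone 6,6-ethylenedioxy-9α,10α-isopropylidenedioxy-1β-methyl-8-methylene-5αH-bicyclo[5.3.0]dec-2-en-4-one
Conditions: Dess–Martin periodinane (1.3 equiv), NaHCO3, CH2Cl2, 0 °C to rt
Reagents that add atoms: none
Why: Dess–Martin oxidation of the secondary allylic alcohol under buffered, non-enolising conditions should give the transposed enone without epimerising the C5 hydrogen that is now α to the carbonyl.

**Step 12**
Reactants: 20 transposed enone
Product: 21 ketone 6,6-ethylenedioxy-9α,10α-isopropylidenedioxy-1β-methyl-8-methylene-5αH-bicyclo[5.3.0]decan-4-one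
Conditions: [(Ph3P)CuH]6 (0.3 equiv), H2O (3 equiv), toluene (degassed), rt
Reagents that add atoms: none
Why: Copper hydride conjugate reduction (hydride to C2, protonation of the copper enolate at C3 by water) is selective for the enone and leaves the isolated exocyclic alkene, which catalytic hydrogenation would not spare.

**Step 13**
Reactants: 21 ketone; 22 isopropylmagnesium chloride
Product: 23 tertiary alcohol 6,6-ethylenedioxy-9α,10α-isopropylidenedioxydauc-8(14)-en-4β-ol
Conditions: CeCl3 (anhydrous, 2 equiv), THF; 22 (2 equiv), −78 °C; then 21, −78 °C to −20 °C; NH4Cl (aq)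
Reagents that add atoms: none
Why: Organocerium-type 1,2-addition (Grignard reagent with CeCl3) suppresses enolisation, β-elimination of the ketal oxygen and β-hydride reduction, and the nucleophile should enter from the α face of the cyclopentanone because C6 with its ketal and the C15 methyl both stand on the β face, so the new hydroxyl is β.

**Step 14**
Reactants: 23 tertiary alcohol
Product: 24 hydroxy ketone 4β-hydroxy-9α,10α-isopropylidenedioxydauc-8(14)-en-6-one
Conditions: PPTS (0.2 equiv), acetone/H2O (20:1), 40 °C
Reagents that add atoms: water, O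
Why: Acid-catalysed hydrolysis of the dioxolane in a large excess of acetone frees the C6 ketone while mass action keeps the acetonide, and, as in the mild hydrolysis of β,γ-unsaturated ketals, a weak acid should neither move the exocyclic double bond into conjugation nor dehydrate the tertiary aldol.

**Step 15**
Reactants: 24 hydroxy ketone
Product: 25 diol 9α,10α-isopropylidenedioxydauc-8(14)-ene-4β,6α-diol
Conditions: Me4NBH(OAc)3 (5 equiv), MeCN/AcOH (1:1), −30 °C to 0 °C
Reagents that add atoms: none
Why: Evans–Saksena hydroxyl-directed reduction: the C4 hydroxyl exchanges onto boron and passes hydride to the C6 carbonyl through a six-membered chair from the β face on which it sits, which should give the 6α-alcohol, while unbound triacetoxyborohydride does not reduce the ketone.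

**Step 16**
Reactants: 25 diol; 26 isovaleryl chloride (3-methylbutanoyl chloride)
Product: 27 ester 6α-(3-methylbutanoyloxy)-9α,10α-isopropylidenedioxydauc-8(14)-en-4β-ol
Conditions: 26 (1.5 equiv), pyridine (3 equiv), DMAP (0.1 equiv), CH2Cl2, 0 °C to rt
Reagents that add atoms: none
Why: DMAP-catalysed acylation (acylpyridinium transfer) should esterify the only secondary hydroxyl, the tertiary C4 hydroxyl being inert under these conditions.

**Step 17**
Reactants: 27 ester
Product: 28 triol ester 6α-(3-methylbutanoyloxy)dauc-8(14)-ene-4β,9α,10α-triol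
Conditions: AcOH/H2O (4:1), 40 °C
Reagents that add atoms: none
Why: Acid hydrolysis of the isopropylidene acetal in aqueous acetic acid is mild enough for the ester, the tertiary alcohol and the exocyclic alkene.

**Step 18**
Reactants: 28 triol ester
Product: 29 target 8α,14-epoxy-6α-(3-methylbutanoyloxy)daucane-4β,9α,10α-triol (CNP0307265.1)
Conditions: VO(acac)2 (5 mol%), tBuOOH (1.5 equiv, in decane), CH2Cl2, 0 °C to rt
Reagents that add atoms: tert-butyl hydroperoxide, CC(C)(C)OO
Why: Vanadium-catalysed hydroxyl-directed epoxidation: the allylic C9 hydroxyl, backed by the homoallylic C10 hydroxyl on the same α face, binds the vanadium alkylperoxide and delivers oxygen to the α face of C8=C14, so the epoxide oxygen should be cis to the C9 hydroxyl as in the target.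

**Compound list** (bicyclo[5.3.0]decane names use daucane numbering)

1 | 3-(2,4-dimethoxyphenyl)propanoic acid | COc1ccc(CCC(=O)O)c(OC)c1 | starting material
2 | 3-(2,4-dimethoxyphenyl)propanoyl chloride | COc1ccc(CCC(=O)Cl)c(OC)c1 | intermediate
3 | N-ethyl-N-nitrosourea | CCN(N=O)C(N)=O | starting material
4 | diazoethane (formed in the flask) | CC=[N+]=[N-] | intermediate
5 | 2-diazo-5-(2,4-dimethoxyphenyl)pentan-3-one | COc1ccc(CCC(=O)C(C)=[N+]=[N-])c(OC)c1 | intermediate
6 | norcaradiene (cyclopropane C1–C5–C10, 6,8-dimethoxy-6,8-diene, C2 ketone; formed in the flask) | COC1=CC(OC)=C[C@@H]3[C@@]2(C)C(=O)CC[C@]123 | intermediate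
7 | (8aR)-4,6-dimethoxy-8a-methyl-3,8a-dihydroazulen-1(2H)-one (C2 ketone, 6,8-dimethoxy-5,7,9-triene, 1β-methyl) | COC1C=C(OC)C=C[C@@]2(C)C(=O)CCC2=1 | intermediate
8 | 6,6:8,8-bis(ethylenedioxy)-1β-methyl-5αH-bicyclo[5.3.0]dec-9-en-2-one (formed in the flask) | C13(OCCO3)CC4(OCCO4)C=C[C@@]2(C)C(=O)CC[C@H]12 | intermediate
9 | 6,6-ethylenedioxy-1β-methyl-5αH-bicyclo[5.3.0]dec-9-ene-2,8-dione | C13(OCCO3)CC(=O)C=C[C@@]2(C)C(=O)CC[C@H]12 | intermediate
10 | 6,6-ethylenedioxy-9α,10α-dihydroxy-1β-methyl-5αH-bicyclo[5.3.0]decane-2,8-dione | C13(OCCO3)CC(=O)[C@@H](O)[C@@H](O)[C@@]2(C)C(=O)CC[C@H]12 | intermediate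
11 | 6,6-ethylenedioxy-9α,10α-isopropylidenedioxy-1β-methyl-5αH-bicyclo[5.3.0]decane-2,8-dione | C13(OCCO3)CC(=O)[C@H]4OC(C)(C)O[C@H]4[C@@]2(C)C(=O)CC[C@H]12 | intermediate
12 | methyltriphenylphosphonium bromide | [Br-].C[P+](c1ccccc1)(c1ccccc1)c1ccccc1 | starting material
13 | methylenetriphenylphosphorane (formed in the flask) | C=P(c1ccccc1)(c1ccccc1)c1ccccc1 | intermediate
14 | 6,6-ethylenedioxy-9α,10α-isopropylidenedioxy-1β-methyl-8-methylene-5αH-bicyclo[5.3.0]decan-2-one | C13(OCCO3)CC(=C)[C@H]4OC(C)(C)O[C@H]4[C@@]2(C)C(=O)CC[C@H]12 | intermediate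
15 | 2-trimethylsilyloxy-2-ene of 14 (formed in the flask) | C13(OCCO3)CC(=C)[C@H]4OC(C)(C)O[C@H]4[C@@]2(C)C(O[Si](C)(C)C)=CC[C@H]12 | intermediate
16 | 6,6-ethylenedioxy-9α,10α-isopropylidenedioxy-1β-methyl-8-methylene-5αH-bicyclo[5.3.0]dec-3-en-2-one | C13(OCCO3)CC(=C)[C@H]4OC(C)(C)O[C@H]4[C@@]2(C)C(=O)C=C[C@H]12 | intermediate
17 | 3α,4α-epoxy-6,6-ethylenedioxy-9α,10α-isopropylidenedioxy-1β-methyl-8-methylene-5αH-bicyclo[5.3.0]decan-2-one | C13(OCCO3)CC(=C)[C@H]4OC(C)(C)O[C@H]4[C@@]2(C)C(=O)[C@H]5O[C@H]5[C@H]12 | intermediate
18 | hydrazone of 17 at C2 (formed in the flask) | C13(OCCO3)CC(=C)[C@H]4OC(C)(C)O[C@H]4[C@@]2(C)C(=NN)[C@H]5O[C@H]5[C@H]12 | intermediate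
19 | 6,6-ethylenedioxy-9α,10α-isopropylidenedioxy-1β-methyl-8-methylene-5αH-bicyclo[5.3.0]dec-2-en-4α-ol | C13(OCCO3)CC(=C)[C@H]4OC(C)(C)O[C@H]4[C@@]2(C)C=C[C@@H](O)[C@H]12 | intermediate
20 | 6,6-ethylenedioxy-9α,10α-isopropylidenedioxy-1β-methyl-8-methylene-5αH-bicyclo[5.3.0]dec-2-en-4-one | C13(OCCO3)CC(=C)[C@H]4OC(C)(C)O[C@H]4[C@@]2(C)C=CC(=O)[C@H]12 | intermediate
21 | 6,6-ethylenedioxy-9α,10α-isopropylidenedioxy-1β-methyl-8-methylene-5αH-bicyclo[5.3.0]decan-4-one | C13(OCCO3)CC(=C)[C@H]4OC(C)(C)O[C@H]4[C@@]2(C)CCC(=O)[C@H]12 | intermediate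
22 | isopropylmagnesium chloride | CC(C)[Mg]Cl | starting material
23 | 6,6-ethylenedioxy-9α,10α-isopropylidenedioxydauc-8(14)-en-4β-ol (4α-isopropyl, 5α-H) | C13(OCCO3)CC(=C)[C@H]4OC(C)(C)O[C@H]4[C@@]2(C)CC[C@@](O)(C(C)C)[C@H]12 | intermediate
24 | 4β-hydroxy-9α,10α-isopropylidenedioxydauc-8(14)-en-6-one | O=C1CC(=C)[C@H]4OC(C)(C)O[C@H]4[C@@]2(C)CC[C@@](O)(C(C)C)[C@H]12 | intermediate
25 | 9α,10α-isopropylidenedioxydauc-8(14)-ene-4β,6α-diol | O[C@H]1CC(=C)[C@H]4OC(C)(C)O[C@H]4[C@@]2(C)CC[C@@](O)(C(C)C)[C@H]12 | intermediate
26 | isovaleryl chloride (3-methylbutanoyl chloride) | CC(C)CC(Cl)=O | starting material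
27 | 6α-(3-methylbutanoyloxy)-9α,10α-isopropylidenedioxydauc-8(14)-en-4β-ol | CC(C)CC(=O)O[C@H]1CC(=C)[C@H]4OC(C)(C)O[C@H]4[C@@]2(C)CC[C@@](O)(C(C)C)[C@H]12 | intermediate
28 | 6α-(3-methylbutanoyloxy)dauc-8(14)-ene-4β,9α,10α-triol | CC(C)CC(=O)O[C@H]1CC(=C)[C@@H](O)[C@@H](O)[C@@]2(C)CC[C@@](O)(C(C)C)[C@H]12 | intermediate
29 | 8α,14-epoxy-6α-(3-methylbutanoyloxy)daucane-4β,9α,10α-triol (CNP0307265.1) | CC(C)CC(=O)O[C@H]1C[C@]2(CO2)[C@@H](O)[C@@H](O)[C@@]2(C)CC[C@@](O)(C(C)C)[C@H]12 | target

**Step count**

Total: 18 steps. Longest linear sequence: 18 steps, from 1 to 29; compounds 3, 12, 22 and 26 are commercial and each enters in a single operation.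

**Steps most likely to fail**

Step 3. The first C–C bond to the ipso carbon gives a zwitterion that both methoxy groups stabilise. If it lives long enough, the ligand no longer controls which face closes the cyclopropane, and the facial selectivity (enantiomeric purity) may be poor. Fallback: starting from 5, the same ring expansion would be run with achiral Rh2(OAc)4 in CH2Cl2 to give racemic azulenone F1. Its enantiomers would be separated by preparative chromatography on a chiral stationary phase with a neutral eluent; the (8aR) enantiomer is 7, where the route is rejoined.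

Step 4. Proton delivery to C5 from the β face, or its reversal under the acid, would give the cis ring fusion, and the hydrolysis stage may fail to tell the two ketals apart. Fallback: starting from 7, dilute aqueous oxalic acid in THF would hydrolyse only the C8 enol ether, with protonation at C5, to the cross-conjugated methoxy dienone F2. In this vinylogous ester the two oxygens are already differentiated, and the C5 hydrogen, γ to the C8 carbonyl, can be equilibrated with DBU to the thermodynamic ring-fusion mixture, from which the trans isomer is taken on. Acid-catalysed addition of ethylene glycol to the vinylogous ester with loss of methanol (PPTS, benzene, 4 Å molecular sieves) would then give 9, where the route is rejoined.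

Step 10. The alkenyl diazene may decompose along radical or anionic side paths instead of losing dinitrogen cleanly, and diimide formed from hydrazine may reduce the exocyclic alkene. Fallback: starting from 17, NaBH4 in MeOH at 0 °C would reduce the C2 ketone to epoxy alcohol F3 (either C2 epimer serves). 1,1'-Thiocarbonyldiimidazole in CH2Cl2 would convert it into O-thiocarbonyl imidazolide F4. Bu3SnH with AIBN in refluxing benzene would then generate the C2 radical, which opens the epoxide at the C3–O bond and, after hydrogen transfer to the C4 alkoxy radical, gives the allylic alcohol with its C4–O bond unchanged. This is 19, where the route is rejoined.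

**Further compounds**

F1 | step 3 | racemic 4,6-dimethoxy-8a-methyl-3,8a-dihydroazulen-1(2H)-one | COC1C=C(OC)C=CC2(C)C(=O)CCC2=1
F2 | step 4 | 6-methoxy-1β-methyl-5αH-bicyclo[5.3.0]deca-6,9-diene-2,8-dione (daucane numbering) | COC1=CC(=O)C=C[C@@]2(C)C(=O)CC[C@H]12
F3 | step 10 | 3α,4α-epoxy-6,6-ethylenedioxy-9α,10α-isopropylidenedioxy-1β-methyl-8-methylene-5αH-bicyclo[5.3.0]decan-2-ol (C2 epimers) | C13(OCCO3)CC(=C)[C@H]4OC(C)(C)O[C@H]4[C@@]2(C)C(O)[C@H]5O[C@H]5[C@H]12
F4 | step 10 | O-(imidazol-1-ylthiocarbonyl) derivative of F3 | C13(OCCO3)CC(=C)[C@H]4OC(C)(C)O[C@H]4[C@@]2(C)C(OC(=S)n6ccnc6)[C@H]5O[C@H]5[C@H]12
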